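All runs were generated by integration with made-up constants.

Two questions stand on this flask, and both ask how far right-handed substrate comes to outweigh left-handed substrate among what is left of the two.

- gamma: left-handed substrate 0.30 M; right-handed substrate 0.30 M; partner 2 equiv; free catalyst 0.55 mol%; the very flask that is asked about, followed so far
- flask: left-handed substrate 0.30 M; partner 2.00 equiv; free catalyst 0.55 mol%; right-handed substrate 0.30 M; time 3.0 min

gamma run (percent of the left-handed substrate and right-handed substrate together charged)

| time / s | right-handed substrate / % | left-handed substrate / % | left-handed product / % |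
|---|---|---|---|
| 10.0 | 41.1 | 30.6 | 17.7 |
| 12.0 | 40.4 | 28.2 | 20.5 |
| 20.0 | 36.5 | 19.9 | 29.6 |
| 30.0 | 32.3 | 14.2 | 34.2 |
| 50.0 | 27.2 | 6.4 | 40.0 |

(readings scatter by 0.5 percentage points)

1. whether the excess of right-handed substrate over left-handed substrate among what is left of the two reaches 80% by 3.0 min (yes / no)
2. the highest excess of right-handed substrate over left-handed substrate among what is left of the two up to 3.0 min

- free catalyst is single-handed; left-handed substrate and right-handed substrate are mirror images of each other, charged as a racemate, each of them at the stated concentration
- the numbers in the tables scatter by 0.5 percentage points (one standard deviation)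

An excess of 80% means right-handed substrate stands at 9.00 times left-handed substrate. Two reckonings of my own reach for the time of that ratio.

The first is a clock on the ratio itself. Its logarithm grows between 10.0 s and 50.0 s at

g = 0.0288 s⁻¹, which reaches the ratio at 76.1 s.

The second counts halvings. At 50.0 s, left-handed substrate stands at a fraction 0.128 of its own charge and right-handed substrate at 0.544, so

s = 3.38

This is the number of halvings of left-handed substrate for each halving of right-handed substrate, the selectivity factor. The wanted ratio then asks right-handed substrate to fall to

0.397 of its own charge, or 19.8% of both charges.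

At its last-stretch rate of 0.00859 s⁻¹, right-handed substrate gets there at 86.7 s.

The two times part by 10.6 s, yet both are far earlier than 3.0 min, so the answer is yes. The readings of right-handed substrate show a fall at 0.0120 s⁻¹ between 10.0 s and 30.0 s, faster than the 0.00859 s⁻¹ after it, so I commit to the later time.

The forecast gives yes and a top of 96%, noting that “apparent selectivity rises from 2.5 towards 4 or more”.

This flask gives yes and a top of 95.4%.

    free catalyst + left-handed substrate ⇌ catalyst intermediate A (K = 2.70 L mol⁻¹, k = 63.0 L mol⁻¹ s⁻¹)
    free catalyst + right-handed substrate ⇌ catalyst intermediate B (K = 1.30 L mol⁻¹, k = 99.0 L mol⁻¹ s⁻¹)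
    partner + catalyst intermediate A → free catalyst + left-handed product (k = 94.0 L mol⁻¹ s⁻¹)
    partner + catalyst intermediate B → free catalyst + right-handed product (k = 30.0 L mol⁻¹ s⁻¹)
    left-handed product ⇌ right-handed product (k = 0.00560 s⁻¹)
    2 partner → self-condensation product (k = 8.60 × 10⁻⁴ L mol⁻¹ s⁻¹)
    2 free catalyst → spent catalyst (k = 0.680 L mol⁻¹ s⁻¹)

The excess passes 80% at 1.43 min, earlier than 3.0 min, with right-handed substrate at 20.5% of both charges. Carried to the end, s turns the 27% of right-handed charge still there, unbound, at 3.00 min into an estimated 1.27% of left-handed charge, and so into an excess of 91.1%, less than the flask's top. The flask's own remainder of left-handed charge is 0.65%, which puts the selectivity factor over the whole run at 3.90.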